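**Retrosynthetic overview**
1. The target comes from debenzylation, α-face dihydroxylation of C8=C9, and direct C6 acyloxylation of 4β-hydroxydauc-8-en-7-one.
2. That enone comes from isopropyl addition to a trans-fused hydroazulene-4,7-dione.
3. The seven-membered ring comes from strain-release retro-Michael opening (C5–C9 bond) of a 5-4-5 tricycle.
4. The tricycle comes from an intramolecular enone–olefin [2+2] photocycloaddition. This step forms a cyclobutane and a cyclopentane together and sets the quaternary C1.
5. The photosubstrate comes from anti-crotylboration of the aldehyde cut out of cis-jasmone. Ring order: the cyclopentenone is bought, the four- and five-membered rings form together, and these two are then merged into the seven-membered ring.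

**Convention:** daucane numbering is used for all bi- and tricyclic compounds. C1 is the ring-fusion carbon bearing CH3, followed by C2 and C3. C4 is the carbon that carries the isopropyl group, C5 is the ring-fusion CH, and C6–C10 are the rest of the seven-membered ring. α is the face of H-5 and β is the face of the C1 methyl.

Step 1
Reactants: 1 cis-jasmone, (Z)-3-methyl-2-(pent-2-en-1-yl)cyclopent-2-en-1-one
Product: 3 2-(2-methyl-5-oxocyclopent-1-en-1-yl)acetaldehyde, via secondary ozonide 2 (not isolated)
Conditions: O3 (1.0 equiv), CH2Cl2, −78 °C; then Me2S, −78 °C to rt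
Reagents that add atoms: ozone [O-][O+]=O
Why: This is a chemoselective ozonolysis (Criegee mechanism) of the electron-rich isolated Z-alkene, since the tetrasubstituted enone C=C is far less nucleophilic, and no stereocentre is formed.

Step 2
Reactants: 3 2-(2-methyl-5-oxocyclopent-1-en-1-yl)acetaldehyde; 4 (E)-crotylboronic acid pinacol ester
Product: 5 2-[(2R,3S)-2-hydroxy-3-methylpent-4-en-1-yl]-3-methylcyclopent-2-en-1-one
Conditions: 4 (1.2 equiv), (S)-3,3'-bis(2,4,6-triisopropylphenyl)-1,1'-binaphthyl-2,2'-diyl hydrogen phosphate (5 mol %), toluene, −30 °C; aqueous work-up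
Reagents that add atoms: none
Why: In this Brønsted-acid-catalysed crotylboration through a closed Zimmerman–Traxler chair, the E-boronate gives the anti pair and the catalyst directs Si-face attack, setting 7R,8S, which serve only as a stereochemical relay.

Step 3
Reactants: 5 2-[(2R,3S)-2-hydroxy-3-methylpent-4-en-1-yl]-3-methylcyclopent-2-en-1-one
Product: 6 (1R,5S,7R,8S,9S)-tricyclic hydroxy ketone (cyclobutane C1–C10–C9–C5 on the α face of the cyclopentanone, cyclopentane C5–C6–C7–C8–C9, 7-OH, 8-CH3)
Conditions: hν (350 nm, Pyrex), MeCN (0.005 M), 0 °C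
Reagents that add atoms: none
Why: In this intramolecular enone–olefin [2+2] photocycloaddition the three-atom tether follows the rule of five (C5–C9 first, then C1–C10), so the cyclopentane and cyclobutane close in one operation, and the C8 methyl and C7 hydroxyl take the convex face of the new bicyclo[3.2.0]heptane, which sends the vinyl group to the α face and sets quaternary C1 as R.

Step 4
Reactants: 6 (1R,5S,7R,8S,9S)-tricyclic hydroxy ketone
Product: 8 (3aR,8aR)-6,8a-dimethyl-1,2,3a,4,8,8a-hexahydroazulene-3,5-dione (trans-fused 4,7-dione with C8=C9), via tricyclic diketone 7 (not isolated)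
Conditions: (C3H7)4N[RuO4] (5 mol %), NMO, 4 Å MS, CH2Cl2, 0 °C; then DBU (10 mol %), −20 °C, AcOH quench
Reagents that add atoms: none
Why: Proposed new method: Ley–Griffith oxidation unmasks a 1,5-diketone whose C8 enolate expels C5 as the C4 enolate (E1cB retro-Michael), driven by about 26 kcal/mol of cyclobutane strain and by enone conjugation and closest in type to the de Mayo retro-aldol and Winkler retro-Mannich fragmentations, and the amidinium ion formed at C8–H on the α face returns its proton to C5 inside the ion pair, so H-5 takes the place of C9 (trans fusion), while any cis epimer can be re-equilibrated with DBU and recycled.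

Step 5
Reactants: 8 (3aR,8aR)-6,8a-dimethyl-1,2,3a,4,8,8a-hexahydroazulene-3,5-dione; 9 isopropylmagnesium chloride
Product: 10 (3R,3aR,8aR)-3-hydroxy-6,8a-dimethyl-3-(propan-2-yl)-2,3,3a,4,8,8a-hexahydroazulen-5(1H)-one (4β-hydroxydauc-8-en-7-one)
Conditions: 9 (1.3 equiv), LaCl3·2LiCl (30 mol %), THF, −40 °C; aq. NH4Cl
Reagents that add atoms: none
Why: In this lanthanide-promoted Grignard 1,2-addition the saturated cyclopentanone reacts ahead of the conjugated ketone (as in the Wieland–Miescher ketone), attack comes from the α face next to H-5 and away from C6 and the C1 methyl to give 4R (OH β, isopropyl α), and the low basicity leaves C5 untouched.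

Step 6
Reactants: 10 4β-hydroxydauc-8-en-7-one; 11 4-(benzyloxy)benzoic acid
Product: 12 (3R,3aS,4R,8aR)-3-hydroxy-6,8a-dimethyl-5-oxo-3-(propan-2-yl)-1,2,3,3a,4,5,8,8a-octahydroazulen-4-yl 4-(benzyloxy)benzoate
Conditions: Mn(OAc)3 (3 equiv), 11 (6 equiv), benzene, reflux (Dean–Stark)
Reagents that add atoms: none
Why: This is a Mn(OAc)3-mediated α'-acyloxylation of an enone (carboxylate transfer within a trivalent manganese enolate) at C6, the only α' position, and the new centre equilibrates through the enol under the acidic reflux to the equatorial 6α ester (H-5/H-6 trans-diaxial, 6R).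

Step 7
Reactants: 12 6α-[4-(benzyloxy)benzoyloxy]-4β-hydroxydauc-8-en-7-one
Product: 13 (3R,3aS,4R,6S,7S,8aR)-3,6,7-trihydroxy-6,8a-dimethyl-5-oxo-3-(propan-2-yl)decahydroazulen-4-yl 4-(benzyloxy)benzoate
Conditions: OsO4 (5 mol %), NMO, citric acid, t-BuOH/H2O, rt
Reagents that add atoms: N-methylmorpholine N-oxide C[N+]1([O-])CCOCC1; water O
Why: This Upjohn dihydroxylation adds syn to the only remaining C=C from the α face, opposite the angular methyl, and sets the 8α,9α cis-diol (8S,9S in daucane numbering).

Step 8
Reactants: 13 benzyl-protected triol ester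
Product: 14 target, (3R,3aS,4R,6S,7S,8aR)-3,6,7-trihydroxy-6,8a-dimethyl-5-oxo-3-(propan-2-yl)decahydroazulen-4-yl 4-hydroxybenzoate
Conditions: H2 (1 atm), Pd/C, EtOAc, rt
Reagents that add atoms: none
Why: Hydrogenolysis of the benzyl aryl ether proceeds under neutral conditions with no alkene left, so no stereocentre and no ester is touched.

**Compound list**
1 | cis-jasmone | CC/C=C\CC1=C(C)CCC1=O | starting material
2 | secondary ozonide, cis-3-ethyl-5-[(2-methyl-5-oxocyclopent-1-en-1-yl)methyl]-1,2,4-trioxolane (relative configuration) | CC[C@H]1OO[C@@H](CC2=C(C)CCC2=O)O1 | intermediate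
3 | 2-(2-methyl-5-oxocyclopent-1-en-1-yl)acetaldehyde | O=CCC1=C(C)CCC1=O | intermediate
4 | (E)-crotylboronic acid pinacol ester | C/C=C/CB1OC(C)(C)C(C)(C)O1 | starting material
5 | 2-[(2R,3S)-2-hydroxy-3-methylpent-4-en-1-yl]-3-methylcyclopent-2-en-1-one | C=C[C@H](C)[C@H](O)CC1=C(C)CCC1=O | intermediate
6 | (1R,5S,7R,8S,9S)-tricyclic hydroxy ketone (5-4-5 photoadduct) | O=C1CC[C@]2(C)C[C@H]3[C@H](C)[C@H](O)C[C@@]123 | intermediate
7 | tricyclic 4,7-diketone | O=C1CC[C@]2(C)C[C@H]3[C@H](C)C(=O)C[C@@]123 | intermediate
8 | (3aR,8aR)-6,8a-dimethyl-1,2,3a,4,8,8a-hexahydroazulene-3,5-dione | O=C1CC[C@]2(C)CC=C(C)C(=O)C[C@H]21 | intermediate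
9 | isopropylmagnesium chloride | CC(C)[Mg]Cl | starting material
10 | 4β-hydroxydauc-8-en-7-one | CC(C)[C@]1(O)CC[C@]2(C)CC=C(C)C(=O)C[C@H]21 | intermediate
11 | 4-(benzyloxy)benzoic acid | OC(=O)c1ccc(OCc2ccccc2)cc1 | starting material
12 | 6α-[4-(benzyloxy)benzoyloxy]-4β-hydroxydauc-8-en-7-one | CC(C)[C@]1(O)CC[C@]2(C)CC=C(C)C(=O)[C@H](OC(=O)c3ccc(OCc4ccccc4)cc3)[C@H]21 | intermediate
13 | benzyl-protected 4β,8α,9α-triol 7-ketone 6α-ester | CC(C)[C@]1(O)CC[C@]2(C)C[C@H](O)[C@](C)(O)C(=O)[C@H](OC(=O)c3ccc(OCc4ccccc4)cc3)[C@H]21 | intermediate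
14 | CNP0241001.1 | CC(C)[C@]1(O)CC[C@]2(C)C[C@H](O)[C@](C)(O)C(=O)[C@H](OC(=O)c3ccc(O)cc3)[C@H]21 | target

**Total step count:** 8. **Longest linear sequence:** 8.

**The three steps most likely to fail**

Step 4 is the weakest point. The fragmentation itself should be easy. C5, however, is fixed only by a proton transfer, and it stays epimerisable as long as the C4 ketone is present. A rough torsional analysis suggests that the cis-fused epimer may be about 1 kcal/mol more stable, so thermodynamic drift would erode the trans isomer.

The fallback sets out from 6 and comes back at 8. It replaces the polar fragmentation by a ketyl fragmentation. Samarium diiodide in THF with t-BuOH reduces the C4 ketone, and the exocyclic cyclobutane bond C5–C9 breaks. The C7 hydroxyl lies on the α face of the new seven-membered ring and can deliver the proton to C5 of the samarium enolate from that face. This gives the saturated 7α-hydroxy ketone F3. Ley–Griffith oxidation then gives the saturated 4,7-diketone F4, and IBX dehydrogenation toward the more substituted C8 gives 8.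

Step 3 can fail in three ways. It may give the crossed regioisomer, show poor facial selectivity because the relay centres are small, or suffer from secondary photochemistry.

The fallback sets out from 5 and comes back at 8. It forms the C1–C10 bond by polar chemistry. Oxidation of 5 gives the β,γ-unsaturated ketone F1. TBSOTf and Et3N enolise F1 toward C8 to give the silyl dienol ether F2. An intramolecular vinylogous Mukaiyama–Michael addition of C10 to C1 then gives 8. This addition is run with Cu(OTf)2 and (S,S)-2,2'-isopropylidenebis(4-tert-butyl-2-oxazoline), so the sense of induction now comes from the catalyst.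

Step 6 can give acetate instead of the aroate. It may also oxidise the γ position (C10), or give the axial ester without equilibration.

**Further compounds**
F1 | step 3 | 3-methyl-2-[(3S)-3-methyl-2-oxopent-4-en-1-yl]cyclopent-2-en-1-one | C=C[C@H](C)C(=O)CC1=C(C)CCC1=O
F2 | step 3 | silyl dienol ether, 2-[2-(tert-butyldimethylsilyloxy)-3-methylpenta-2,4-dien-1-yl]-3-methylcyclopent-2-en-1-one (ring CH2 cis to vinyl) | C=C/C(C)=C(\CC1=C(C)CCC1=O)O[Si](C)(C)C(C)(C)C
F3 | step 4 | trans-fused saturated 7α-hydroxy-8-methyl 4-ketone | O=C1CC[C@]2(C)CC[C@H](C)[C@H](O)C[C@H]21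
F4 | step 4 | trans-fused saturated 4,7-diketone | O=C1CC[C@]2(C)CC[C@H](C)C(=O)C[C@H]21
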